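## Analysis of the target

Plicatic acid (27) is a 1-aryltetralin. The aromatic ring A (6-methoxy, 7-hydroxy) is fused to the saturated ring B (C1–C4), and C1 carries ring C, a 3,4-dihydroxy-5-methoxyphenyl group. Ring B holds three contiguous stereocentres: the doubly benzylic methine C1 and the two fully substituted carbinol carbons C2 (hydroxyl and carboxyl) and C3 (hydroxyl and the hydroxymethyl carbon C9). The C2 and C3 hydroxyls lie on opposite faces of ring B, as do the carboxyl carbon on C2 and C9 on C3; the ring C aryl group is cis to the C2 hydroxyl and trans to the carboxyl group. Applied to the structure as drawn, the CIP rules give (1S,2S,3R). Sensitive features are the catechol and phenol (air oxidation, above all in base) and the α-hydroxy acid with its vicinal tertiary alcohol (retro-aldol cleavage, lactonisation onto C9–OH). The difficulty is density: two adjacent quaternary oxygenated carbons next to a hindered diarylmethine, and neither C2 nor C3 can be corrected once made. The strategy rests on two features. The C2–C3 unit, with trans oxygens and trans carbon substituents, has the pattern and geometry of the (E)-enediol diacid dihydroxyfumaric acid (17). Ring B is a benzo-fused cyclohexene, the product type of an o-quinodimethane [4+2] cycloaddition that forms C1–C2 and C3–C4.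

## Retrosynthetic reasoning

**27 back to 24 (via 26 and 25).** The three phenolic O–H bonds are traced back to benzyl ethers, removed last by hydrogenolysis so that the free catechol never meets base. The single enantiomer is traced back to the racemic acid 24 through its salt 25 with a chiral amine. The cut is placed here because 24 is the first intermediate with a carboxylic acid handle and is still lipophilic enough to crystallise as a salt.

**24 back to 22 (via 23).** The acid comes from the C2 methyl ester of 23, and C9 of 23 from the C3 ester of diol diester 22. The forward reduction must distinguish two α-hydroxy esters. The C3 ester sits next to the C4 methylene, the C2 ester next to the aryl-bearing C1, so the distinction is steric.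

**22 back to 21.** The two tertiary hydroxyls are carried as acetates. These are what make the enediol of the C4 building block a stable, isolable alkene, and they come off by transesterification without touching the methyl esters.

**21 back to 16 and 19 (via 20).** C1–C2 and C3–C4 are cut together. No other pair of cuts leaves C2 and C3 joined with all four of their heteroatom-bearing substituents intact. What falls out is the tetrasubstituted alkene 19 and the o-quinodimethane 20. The forward reaction must close ring B and fix three stereocentres at once: the E geometry of 19 gives the trans relationships at C2/C3, and the orientation of 19 towards the outward aryl group of 20 fixes C1. Diene 20 is stored as benzocyclobutene 16, whose own stereocentre disappears on ring opening.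

**19 back to 17 (via 18).** Acetylation and esterification lead back to commercial dihydroxyfumaric acid 17, which supplies C2, C3, the carboxyl carbon and C9 at their final oxidation levels or one reduction away.

**16 back to 14.** The aryl–CH2 bond of the four-membered ring is cut. The forward step is an aryllithium closing onto a primary bromide, which needs only an ortho bromine on ring A and a 2,2-diarylethyl bromide.

**14 back to 9 (via 13, 11, 10).** The CH2Br carbon is not present in the two aryl building blocks. It is added as a methylene to ketone 10, and hydroboration of 11 moves the functionality to the terminal carbon (13). Ketone 10 is the oxidation product of carbinol 9.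

**9 back to 7 and 4 (via 8), and on to 5 and 1.** The diaryl carbinol C–C bond is cut between ring C as nucleophile (aryllithium 8 from bromide 4) and ring A as aldehyde 7, which keeps its bromine for the later ring closure. Bromide 4 comes from 1 by aldehyde-to-phenol oxidation (3) and benzylation. Aldehyde 7 comes from isovanillin 5 by benzylation (6) and bromination para to the benzyloxy group.

## Alternatives that were turned down

**Alternative 1:** The C1–H and C2–O bonds are taken back to an epoxide across C1 and C2, and this to a flat C1=C2 double bond in a 1-aryl-3,4-dihydronaphthalene. Its C2 carries an allylic hydroxymethyl group, and its C3 carbinol is already in place as an acetonide with C9. Forward, epoxidation with Ti(OiPr)4, diethyl tartrate and tert-butyl hydroperoxide would place the oxygen on the face cis to C9 and give epoxy alcohol A1. Hydride opening at C1 with inversion would then set C1, and the C2 hydroxymethyl group would be oxidised to the acid.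
- For it: the epoxidation is reagent-controlled, so absolute configuration comes from the tartrate and no resolution is needed. On this point it is stronger than the chosen route. C1 then follows stereospecifically.
- Against it: the alkene is tetrasubstituted, conjugated to two electron-rich rings and flanked by a quaternary centre, a poor substrate for this catalyst. The existing C3 centre makes it a case of double stereodifferentiation. A1 is a doubly benzylic, donor-substituted epoxide that the Lewis-acidic titanium can ionise. C3 must be built beforehand, and the C2 carbon must be oxidised late beside three electron-rich rings.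
- Comparison: it sets the centres one at a time over a longer linear sequence. The cycloaddition forms C1, C2, C3 and both ring B bonds in one operation, with C2 already at the acid oxidation level. It gives up absolute control and recovers it by a late resolution.

**Alternative 2:** The C3–C9 bond is disconnected. A 3-tetralone with C1 and C2 finished is converted into its C3=C4 silyl enol ether, and the C2 hydroxyl is silylated as a (bromomethyl)dimethylsilyl ether. Bu3SnH and AIBN generate the α-silyl radical, which closes 5-exo onto C3. The benzylic C4 radical takes hydrogen from the stannane to give the cis-fused siloxane A2, and a Tamao oxidation would unveil C9–OH.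
- For it: delivery from the C2 oxygen through a five-membered ring can only place C9 cis to that oxygen, which is the relationship in the target. This is a more secure argument than the exo/endo preference on which the chosen route depends.
- Against it: the radical attacks the oxygen-bearing, fully substituted carbon of an electron-rich enol ether, which is hindered and polarity-mismatched. The crowded tertiary C2 hydroxyl must first be silylated. Tin is stoichiometric. The step solves C3 only: C1, C2 and ring B need their own multistep construction before it, and two more steps follow it.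
- Comparison: the cycloaddition route is ahead in step count and convergence. In place of the tether's certainty it makes all three centres together from two simple components.

**Alternative 3:** The C4–C4a bond is cut. C2 (hydroxyl, ester) bears a 3-hydroxyoxetan-3-yl group as latent C3 and is tied to ring A only through C1. Under Sc(OTf)3 the ring A carbon para to the benzyloxy group attacks one of the two diastereotopic oxetane methylenes. This closes ring B, creates C3 and frees the other arm as C9–OH, giving A3.
- For it: a catalytic, mild Friedel–Crafts step turns a prochiral oxetane into the quaternary carbinol and the hydroxymethyl group at once, driven by strain release at the best-activated position of ring A. In mildness and in economy for C3 and C9 it is at least the equal of the chosen key step.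
- Against it: A3 has no substituent on C1. The ring C aryl would have to be introduced later at a benzylic methylene that must be told apart from the equally benzylic C4, next to a quaternary centre and with control of configuration. The C1/C2 relationship is postponed, not solved. The choice between the two oxetane methylenes rests on a small conformational bias, and C2 must first be made as a single enantiomer.
- Comparison: the chosen strategy carries the C1 aryl into the ring-forming step and fixes it there relative to C2 and C3.

Key step: step 13

Remarks on the chemistry: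
- Compounds 21–24 are racemates. Their names and SMILES give the relative configuration, drawn as the enantiomer that step 17 retains.
- Anions that are only protonated on aqueous work-up (alkoxides, phenolates, carboxylates, borate esters) are not numbered apart from their neutral forms.

## Route

Step 1
Reactants: 1 5-bromo-2-hydroxy-3-methoxybenzaldehyde
Product: 3 5-bromo-3-methoxybenzene-1,2-diol, via aryl formate 2 (not isolated)
Conditions: H2O2 (30% aq.), NaOH (aq.), N2, 0 °C to rt; then HCl
Reagents that add atoms: hydrogen peroxide, OO
Why: Dakin oxidation: hydroperoxide adds to the aldehyde, the electron-rich aryl group migrates to oxygen to give formate 2, and this is saponified in the alkaline medium. The ortho hydroxyl makes the migration fast and the bromine is untouched.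

Step 2
Reactants: 3 5-bromo-3-methoxybenzene-1,2-diol
Product: 4 1,2-bis(benzyloxy)-5-bromo-3-methoxybenzene
Conditions: BnBr, K2CO3, DMF, N2, 60 °C
Reagents that add atoms: benzyl bromide, BrCc1ccccc1
Why: Williamson ether synthesis on both phenols under mild carbonate conditions. Nitrogen protects the catechol until it is alkylated.

Step 3
Reactants: 5 isovanillin
Product: 6 3-(benzyloxy)-4-methoxybenzaldehyde
Conditions: BnBr, K2CO3, DMF, rt
Reagents that add atoms: benzyl bromide, BrCc1ccccc1
Why: Williamson ether synthesis of the single phenol.

Step 4
Reactants: 6 3-(benzyloxy)-4-methoxybenzaldehyde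
Product: 7 5-(benzyloxy)-2-bromo-4-methoxybenzaldehyde
Conditions: Br2, NaOAc, AcOH, rt
Reagents that add atoms: bromine, BrBr
Why: Electrophilic aromatic bromination at the position para to the benzyloxy group and ortho to the formyl group, the most activated unhindered site (the same regiochemistry as for veratraldehyde). Acetate buffers the HBr so the benzyl ether survives.

Step 5
Reactants: 4 1,2-bis(benzyloxy)-5-bromo-3-methoxybenzene; 7 5-(benzyloxy)-2-bromo-4-methoxybenzaldehyde
Product: 9 diaryl carbinol, via aryllithium 8 (not isolated)
Conditions: nBuLi (1.05 equiv), THF, −78 °C; then 7, −78 to 0 °C; then H2O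
Reagents that add atoms: none
Why: Bromine–lithium exchange on 4 is fast at −78 °C, and aryllithium 8 adds to the aldehyde of 7 (1,2-addition) far faster than it exchanges with the aryl bromide of 7. The new carbinol centre is racemic and is removed in step 6.

Step 6
Reactants: 9 diaryl carbinol
Product: 10 diaryl ketone
Conditions: MnO2, CH2Cl2, rt
Reagents that add atoms: none
Why: MnO2 oxidation of a doubly benzylic alcohol to the benzophenone; nothing else in the molecule is oxidisable under these conditions.

Step 7
Reactants: 10 diaryl ketone
Product: 11 1,1-diarylethylene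
Conditions: MePPh3Br, KOtBu, THF, 0 to 65 °C
Reagents that add atoms: methyltriphenylphosphonium bromide, C[P+](c1ccccc1)(c1ccccc1)c1ccccc1.[Br-]
Why: Wittig methylenation of a non-enolisable diaryl ketone. Heating overcomes the hindrance of the ortho bromine, and an alkoxide base leaves the aryl bromide intact.

Step 8
Reactants: 11 1,1-diarylethylene
Product: 13 2,2-diarylethanol, via B-alkyl-9-BBN adduct 12 (not isolated)
Conditions: 9-BBN, THF, 65 °C; then NaOH, H2O2, 0 °C to rt
Reagents that add atoms: 9-borabicyclo[3.3.1]nonane (boron framework of 12, only hydrogen in 13), [H]B1C2CCCC1CCC2; hydrogen peroxide, OO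
Why: Hydroboration–oxidation: boron adds to the terminal carbon of the 1,1-disubstituted alkene (anti-Markovnikov), and alkaline peroxide replaces it by hydroxyl. The new diarylmethine centre is racemic and is lost in step 13.

Step 9
Reactants: 13 2,2-diarylethanol
Product: 14 2,2-diarylethyl bromide
Conditions: CBr4, PPh3, CH2Cl2, 0 °C to rt
Reagents that add atoms: tetrabromomethane, BrC(Br)(Br)Br
Why: Appel bromination of the primary alcohol under neutral conditions, which avoids ionisation or elimination at the neighbouring diarylmethine.

Step 10
Reactants: 14 2,2-diarylethyl bromide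
Product: 16 1-arylbenzocyclobutene, via aryllithium 15 (not isolated)
Conditions: nBuLi (1.05 equiv), THF/hexane, −100 °C; then warm to rt
Reagents that add atoms: none
Why: Parham cyclisation: at −100 °C bromine–lithium exchange at the aryl bromide outpaces any reaction of the primary alkyl bromide. On warming, aryllithium 15 displaces bromide intramolecularly (4-exo-tet), as in the classical preparation of benzocyclobutene from 2-bromophenethyl bromide.

Step 11
Reactants: 17 dihydroxyfumaric acid
Product: 18 dimethyl (E)-2,3-dihydroxybut-2-enedioate
Conditions: HCl (gas), MeOH, 0 °C to rt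
Reagents that add atoms: methanol, CO
Why: Fischer esterification in cold acidic methanol, from which the diester crystallises. Heat and water, which promote decarboxylation of the enediol acid, are avoided.

Step 12
Reactants: 18 dimethyl (E)-2,3-dihydroxybut-2-enedioate
Product: 19 dimethyl (E)-2,3-diacetoxybut-2-enedioate
Conditions: Ac2O, pyridine, DMAP (cat.), CH2Cl2, 0 °C
Reagents that add atoms: acetic anhydride, CC(=O)OC(C)=O
Why: O-Acylation of both enol hydroxyls. The E isomer, with each acetoxy group cis to the vicinal ester, is the less dipolar arrangement and should be kept at 0 °C; the geometry is to be confirmed before use.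

Step 13
Reactants: 16 1-arylbenzocyclobutene; 19 dimethyl (E)-2,3-diacetoxybut-2-enedioate
Product: 21 racemic 1-aryltetralin diacetate diester, via o-quinodimethane 20 (not isolated)
Conditions: 19 (4 equiv), o-xylene, 140 °C, sealed tube, BHT (cat.), slow addition of 16
Reagents that add atoms: none
Why: Proposed new method: on heating, 16 undergoes conrotatory 4π electrocyclic ring opening with the aryl group turning outward, giving (E)-o-quinodimethane 20, which adds 19 across its two exocyclic termini in a concerted suprafacial [4+2] cycloaddition driven by the return of aromaticity to ring A; the closest known reaction type is the Diels–Alder trapping of benzocyclobutene-derived o-quinodimethanes by fumarates and other di- or trisubstituted acceptor alkenes, whereas a tetrasubstituted bis(acyloxy)fumarate has not been used as the 2π partner. Ring B is closed in the cycloaddition itself, C1–C2 and C3–C4 forming together as the two new σ bonds of the six-membered ring (intermolecular [4+2], no separate ring-closing event). At C2 and C3 the E geometry of 19 is transferred suprafacially, so the two acetoxy groups, and likewise the two esters, end up trans. C1 is fixed relative to C2 by the outward aryl group of 20 together with the orientation of 19: the wanted isomer arises when the C2 ester is exo and the C2 acetoxy group endo, which places the aryl group cis to the C2 oxygen. Both orientations carry one ester and one acetoxy group endo, so secondary orbital effects cancel and the preference should rest on the smaller demand of an oxygen substituent, compared with a methoxycarbonyl group, next to the outward aryl group. Nothing controls the face of 19, so 21 forms as a racemate. The step also needs 20 to be trapped faster than it dimerises, which the excess of 19 and the slow addition of 16 are meant to secure; reclosure of 20 only regenerates 16.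

Step 14
Reactants: 21 racemic 1-aryltetralin diacetate diester
Product: 22 racemic diol diester
Conditions: K2CO3 (0.2 equiv), MeOH, 0 °C to rt
Reagents that add atoms: none
Why: Zemplén-type transesterification: the tertiary α-acyloxy esters are activated acetates and are cleaved by methoxide, while exchange at the methyl esters is degenerate. The quaternary carbinols cannot epimerise.

Step 15
Reactants: 22 racemic diol diester
Product: 23 racemic triol monoester
Conditions: LiBH4 (1.5 equiv), THF, 0 °C; then H2O
Reagents that add atoms: none
Why: Regioselective ester reduction by LiBH4, aided by lithium chelation to the α-hydroxyl: the C3 ester next to the C4 methylene is more accessible than the C2 ester wedged between the aryl-bearing C1 and C3. Lactonisation of the new alkoxide onto the C2 ester, which would open the way to over-reduction, would need a trans-fused five-membered ring and should be slow.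

Step 16
Reactants: 23 racemic triol monoester
Product: 24 racemic tri-O-benzyl acid
Conditions: LiOH, THF/H2O, 40 °C; then 1 M HCl to pH 2–3, 0 °C
Reagents that add atoms: lithium hydroxide, [Li+].[OH-]
Why: Saponification of the hindered C2 methyl ester, then cold acidification to the free α-hydroxy acid. The phenols are still benzylated, so nothing is exposed to air oxidation in base.

Step 17
Reactants: 24 racemic tri-O-benzyl acid
Product: 25 1-phenylethylammonium salt of the (1S,2S,3R) acid
Conditions: 1-phenylethylamine (0.5 equiv; amine enantiomer chosen to crystallise with the (1S,2S,3R) acid), EtOH/EtOAc, 60 °C to rt; recrystallisation to constant rotation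
Reagents that add atoms: 1-phenylethylamine, CC(N)c1ccccc1
Why: Classical resolution through diastereomeric salts, which differ in solubility. With half an equivalent of amine the other enantiomer stays in solution as the free acid.

Step 18
Reactants: 25 1-phenylethylammonium salt of the (1S,2S,3R) acid
Product: 27 plicatic acid, via ammonium salt 26 (not isolated)
Conditions: H2 (1 atm), Pd/C (10% palladium on carbon), MeOH, rt; then sulfonic acid resin (H+ form), MeOH/H2O
Reagents that add atoms: none
Why: Hydrogenolysis of the three benzyl ethers under neutral conditions; the core has no benzylic C–O bond, so only the protecting groups are cleaved. The acidic resin then retains the amine and releases the free acid, and no base touches the free catechol.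

## Compound list

1 | 5-bromo-2-hydroxy-3-methoxybenzaldehyde | COc1cc(Br)cc(C=O)c1O | starting material
2 | 5-bromo-2-hydroxy-3-methoxyphenyl formate | COc1cc(Br)cc(OC=O)c1O | intermediate
3 | 5-bromo-3-methoxybenzene-1,2-diol | COc1cc(Br)cc(O)c1O | intermediate
4 | 1,2-bis(benzyloxy)-5-bromo-3-methoxybenzene | COc1cc(Br)cc(OCc2ccccc2)c1OCc1ccccc1 | intermediate
5 | isovanillin (3-hydroxy-4-methoxybenzaldehyde) | COc1ccc(C=O)cc1O | starting material
6 | 3-(benzyloxy)-4-methoxybenzaldehyde | COc1ccc(C=O)cc1OCc1ccccc1 | intermediate
7 | 5-(benzyloxy)-2-bromo-4-methoxybenzaldehyde | COc1cc(Br)c(C=O)cc1OCc1ccccc1 | intermediate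
8 | [3,4-bis(benzyloxy)-5-methoxyphenyl]lithium | [Li]c1cc(OC)c(OCc2ccccc2)c(OCc2ccccc2)c1 | intermediate
9 | [5-(benzyloxy)-2-bromo-4-methoxyphenyl][3,4-bis(benzyloxy)-5-methoxyphenyl]methanol (racemic) | COc1cc(Br)c(cc1OCc1ccccc1)C(O)c1cc(OC)c(OCc2ccccc2)c(OCc2ccccc2)c1 | intermediate
10 | [5-(benzyloxy)-2-bromo-4-methoxyphenyl][3,4-bis(benzyloxy)-5-methoxyphenyl]methanone | COc1cc(Br)c(cc1OCc1ccccc1)C(=O)c1cc(OC)c(OCc2ccccc2)c(OCc2ccccc2)c1 | intermediate
11 | 1-(benzyloxy)-4-bromo-5-{1-[3,4-bis(benzyloxy)-5-methoxyphenyl]ethenyl}-2-methoxybenzene | COc1cc(Br)c(cc1OCc1ccccc1)C(=C)c1cc(OC)c(OCc2ccccc2)c(OCc2ccccc2)c1 | intermediate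
12 | 9-{2-[5-(benzyloxy)-2-bromo-4-methoxyphenyl]-2-[3,4-bis(benzyloxy)-5-methoxyphenyl]ethyl}-9-borabicyclo[3.3.1]nonane | COc1cc(Br)c(cc1OCc1ccccc1)C(CB1C2CCCC1CCC2)c1cc(OC)c(OCc2ccccc2)c(OCc2ccccc2)c1 | intermediate
13 | 2-[5-(benzyloxy)-2-bromo-4-methoxyphenyl]-2-[3,4-bis(benzyloxy)-5-methoxyphenyl]ethan-1-ol (racemic) | COc1cc(Br)c(cc1OCc1ccccc1)C(CO)c1cc(OC)c(OCc2ccccc2)c(OCc2ccccc2)c1 | intermediate
14 | 1-(benzyloxy)-4-bromo-5-{2-bromo-1-[3,4-bis(benzyloxy)-5-methoxyphenyl]ethyl}-2-methoxybenzene (racemic) | COc1cc(Br)c(cc1OCc1ccccc1)C(CBr)c1cc(OC)c(OCc2ccccc2)c(OCc2ccccc2)c1 | intermediate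
15 | {4-(benzyloxy)-2-{2-bromo-1-[3,4-bis(benzyloxy)-5-methoxyphenyl]ethyl}-5-methoxyphenyl}lithium | COc1cc([Li])c(cc1OCc1ccccc1)C(CBr)c1cc(OC)c(OCc2ccccc2)c(OCc2ccccc2)c1 | intermediate
16 | 4-(benzyloxy)-7-[3,4-bis(benzyloxy)-5-methoxyphenyl]-3-methoxybicyclo[4.2.0]octa-1,3,5-triene (1-arylbenzocyclobutene, racemic) | COc1cc2CC(c3cc(OCc4ccccc4)c(OCc4ccccc4)c(OC)c3)c2cc1OCc1ccccc1 | intermediate
17 | dihydroxyfumaric acid | OC(=O)/C(O)=C(O)/C(=O)O | starting material
18 | dimethyl (E)-2,3-dihydroxybut-2-enedioate | COC(=O)/C(O)=C(O)/C(=O)OC | intermediate
19 | dimethyl (E)-2,3-diacetoxybut-2-enedioate | COC(=O)/C(OC(C)=O)=C(OC(C)=O)/C(=O)OC | intermediate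
20 | 2-(benzyloxy)-6-{(E)-[3,4-bis(benzyloxy)-5-methoxyphenyl]methylidene}-3-methoxy-5-methylidenecyclohexa-1,3-diene (o-quinodimethane, aryl outward) | COC1=CC(=C)/C(=C/c2cc(OCc3ccccc3)c(OCc3ccccc3)c(OC)c2)C=C1OCc1ccccc1 | intermediate
21 | dimethyl 2,3-diacetoxy-7-(benzyloxy)-1-[3,4-bis(benzyloxy)-5-methoxyphenyl]-6-methoxy-1,2,3,4-tetrahydronaphthalene-2,3-dicarboxylate (racemate; aryl cis to C2 acetoxy, the two acetoxy groups trans, the two esters trans) | COc1cc2c(cc1OCc1ccccc1)[C@H](c1cc(OCc3ccccc3)c(OCc3ccccc3)c(OC)c1)[C@@](OC(C)=O)(C(=O)OC)[C@](OC(C)=O)(C(=O)OC)C2 | intermediate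
22 | dimethyl 7-(benzyloxy)-1-[3,4-bis(benzyloxy)-5-methoxyphenyl]-2,3-dihydroxy-6-methoxy-1,2,3,4-tetrahydronaphthalene-2,3-dicarboxylate (racemate; aryl cis to C2–OH, hydroxyls trans, esters trans) | COc1cc2c(cc1OCc1ccccc1)[C@H](c1cc(OCc3ccccc3)c(OCc3ccccc3)c(OC)c1)[C@@](O)(C(=O)OC)[C@](O)(C(=O)OC)C2 | intermediate
23 | methyl 7-(benzyloxy)-1-[3,4-bis(benzyloxy)-5-methoxyphenyl]-2,3-dihydroxy-3-(hydroxymethyl)-6-methoxy-1,2,3,4-tetrahydronaphthalene-2-carboxylate (racemate; aryl cis to C2–OH, hydroxyls trans, ester trans to hydroxymethyl) | COc1cc2c(cc1OCc1ccccc1)[C@H](c1cc(OCc3ccccc3)c(OCc3ccccc3)c(OC)c1)[C@@](O)(C(=O)OC)[C@](O)(CO)C2 | intermediate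
24 | 7-(benzyloxy)-1-[3,4-bis(benzyloxy)-5-methoxyphenyl]-2,3-dihydroxy-3-(hydroxymethyl)-6-methoxy-1,2,3,4-tetrahydronaphthalene-2-carboxylic acid (racemate, same relative configuration) | COc1cc2c(cc1OCc1ccccc1)[C@H](c1cc(OCc3ccccc3)c(OCc3ccccc3)c(OC)c1)[C@@](O)(C(=O)O)[C@](O)(CO)C2 | intermediate
25 | 1-phenylethylammonium (1S,2S,3R)-7-(benzyloxy)-1-[3,4-bis(benzyloxy)-5-methoxyphenyl]-2,3-dihydroxy-3-(hydroxymethyl)-6-methoxy-1,2,3,4-tetrahydronaphthalene-2-carboxylate (single-enantiomer amine, drawn without its configuration here, in 26 and in step 17) | COc1cc2c(cc1OCc1ccccc1)[C@H](c1cc(OCc3ccccc3)c(OCc3ccccc3)c(OC)c1)[C@@](O)(C([O-])=O)[C@](O)(CO)C2.CC([NH3+])c1ccccc1 | intermediate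
26 | 1-phenylethylammonium salt of plicatic acid | COc1cc2c(cc1O)[C@H](c1cc(O)c(O)c(OC)c1)[C@@](O)(C([O-])=O)[C@](O)(CO)C2.CC([NH3+])c1ccccc1 | intermediate
27 | plicatic acid, (1S,2S,3R)-1-(3,4-dihydroxy-5-methoxyphenyl)-2,3,7-trihydroxy-3-(hydroxymethyl)-6-methoxy-1,2,3,4-tetrahydronaphthalene-2-carboxylic acid | COc1cc2c(cc1O)[C@H](c1cc(O)c(O)c(OC)c1)[C@@](O)(C(=O)O)[C@](O)(CO)C2 | target

## Step count and least certain steps

Total: 18 steps. Longest linear sequence: 14 steps (from 5 through steps 3–10 and 13–18; the branch from 1 is equally long).

**Step 13 (key step, proposed new method).** The tetrasubstituted, doubly acyloxy-substituted alkene may capture the o-quinodimethane too slowly, so that dimerisation or oligomerisation of the diene takes over. Where capture succeeds, the exo/endo preference at C2 may be small, because both orientations place one ester and one acetoxy group endo; this would give a mixture of C1 epimers. The fallback uses known reactions only. It sets out from aryllithium 8 and returns at 23.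
- Formylation of 8 with DMF gives 3,4-bis(benzyloxy)-5-methoxybenzaldehyde F1.
- Commercial 2-[4-(benzyloxy)-3-methoxyphenyl]acetic acid is activated with 1,1′-carbonyldiimidazole to acyl imidazolide F2. This acylates the magnesium enolate of potassium methyl malonate (MgCl2, Et3N), and decarboxylation gives β-keto ester F3.
- Knoevenagel condensation of F1 with F3 (piperidinium acetate, removal of water) gives arylidene keto ester F4.
- Nucleophilic epoxidation (tert-butyl hydroperoxide, DBU) gives epoxide F5.
- BF3·OEt2 in CH2Cl2 at −78 °C opens the epoxide at the benzylic carbon, which the para-benzyloxy group of ring C stabilises. Ring A attacks this carbon para to its methoxy group (intramolecular Friedel–Crafts alkylation) to give tetralone F6. The C2 oxygen is kept from the epoxide, and allylic strain in the benzylic cation should place the aryl group cis to the C2 hydroxyl.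
- Takai–Lombardo methylenation (Zn, CH2Br2, TiCl4) gives exocyclic alkene F7.
- OsO4/NMO dihydroxylation anti to the allylic C2 hydroxyl delivers 23, from which steps 16–18 follow.

**Step 10.** Elimination across the diarylmethine and the CH2Br group, or intermolecular alkylation, may compete with closure of the strained four-membered ring. The fallback reaches the same diene from an open-chain precursor, sets out from 9 and returns at 21. Treatment of 9 with nBuLi (2.2 equiv; alkoxide formation, then bromine–lithium exchange) and paraformaldehyde gives diol F8. SOCl2 converts it into dichloride F9, used crude. NaI in DMF at 70 °C in the presence of 19 induces 1,4-elimination to 20, which is trapped as 21.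

**Step 15.** The two α-hydroxy esters may not be told apart well enough, or reduction may run on past the hydroxy ester. The fallback sets out from 22 and returns at 23. One equivalent of LiOH (THF/H2O, 0 °C) saponifies the less hindered C3 ester to monoacid F10, the carboxylate then retarding the second hydrolysis. BH3·SMe2 reduces the acid in the presence of the ester to give 23.

**Step 17.** The diastereomeric salts may fail to crystallise or may differ too little in solubility. The two enantiomers of the amine give mirror-image outcomes, and the one that deposits the salt of the wanted acid is chosen by trial. The fallback replaces crystallisation by chromatography, sets out from 24 and returns at 27. Preparative HPLC on an amylose tris(3,5-dimethylphenylcarbamate) phase (hexane/iPrOH/TFA) gives the single-enantiomer acid F11, which is hydrogenolysed (H2, Pd/C, MeOH) to 27.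

## Further compounds

F1 | step 13 | 3,4-bis(benzyloxy)-5-methoxybenzaldehyde | COc1cc(C=O)cc(OCc2ccccc2)c1OCc1ccccc1
F2 | step 13 | 2-[4-(benzyloxy)-3-methoxyphenyl]-1-(1H-imidazol-1-yl)ethan-1-one | COc1cc(CC(=O)n2ccnc2)ccc1OCc1ccccc1
F3 | step 13 | methyl 4-[4-(benzyloxy)-3-methoxyphenyl]-3-oxobutanoate | COC(=O)CC(=O)Cc1ccc(OCc2ccccc2)c(OC)c1
F4 | step 13 | methyl 2-{[3,4-bis(benzyloxy)-5-methoxyphenyl]methylidene}-4-[4-(benzyloxy)-3-methoxyphenyl]-3-oxobutanoate (E/Z mixture) | COC(=O)C(=Cc1cc(OC)c(OCc2ccccc2)c(OCc2ccccc2)c1)C(=O)Cc1ccc(OCc2ccccc2)c(OC)c1
F5 | step 13 | methyl 2-{2-[4-(benzyloxy)-3-methoxyphenyl]acetyl}-3-[3,4-bis(benzyloxy)-5-methoxyphenyl]oxirane-2-carboxylate (racemic diastereomer mixture) | COC(=O)C1(OC1c1cc(OC)c(OCc2ccccc2)c(OCc2ccccc2)c1)C(=O)Cc1ccc(OCc2ccccc2)c(OC)c1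
F6 | step 13 | methyl 7-(benzyloxy)-1-[3,4-bis(benzyloxy)-5-methoxyphenyl]-2-hydroxy-6-methoxy-3-oxo-1,2,3,4-tetrahydronaphthalene-2-carboxylate (racemate; aryl cis to C2–OH) | COc1cc2c(cc1OCc1ccccc1)[C@H](c1cc(OCc3ccccc3)c(OCc3ccccc3)c(OC)c1)[C@@](O)(C(=O)OC)C(=O)C2
F7 | step 13 | methyl 7-(benzyloxy)-1-[3,4-bis(benzyloxy)-5-methoxyphenyl]-2-hydroxy-6-methoxy-3-methylidene-1,2,3,4-tetrahydronaphthalene-2-carboxylate (racemate; aryl cis to C2–OH) | COc1cc2c(cc1OCc1ccccc1)[C@H](c1cc(OCc3ccccc3)c(OCc3ccccc3)c(OC)c1)[C@@](O)(C(=O)OC)C(=C)C2
F8 | step 10 | [5-(benzyloxy)-2-(hydroxymethyl)-4-methoxyphenyl][3,4-bis(benzyloxy)-5-methoxyphenyl]methanol (racemic) | COc1cc(CO)c(cc1OCc1ccccc1)C(O)c1cc(OC)c(OCc2ccccc2)c(OCc2ccccc2)c1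
F9 | step 10 | 1-(benzyloxy)-4-(chloromethyl)-5-{chloro[3,4-bis(benzyloxy)-5-methoxyphenyl]methyl}-2-methoxybenzene (racemic) | COc1cc(CCl)c(cc1OCc1ccccc1)C(Cl)c1cc(OC)c(OCc2ccccc2)c(OCc2ccccc2)c1
F10 | step 15 | 6-(benzyloxy)-4-[3,4-bis(benzyloxy)-5-methoxyphenyl]-2,3-dihydroxy-7-methoxy-3-(methoxycarbonyl)-1,2,3,4-tetrahydronaphthalene-2-carboxylic acid (racemate; the C3 acid of 22, numbered from the acid carbon) | COc1cc2c(cc1OCc1ccccc1)[C@H](c1cc(OCc3ccccc3)c(OCc3ccccc3)c(OC)c1)[C@@](O)(C(=O)OC)[C@](O)(C(=O)O)C2
F11 | step 17 | (1S,2S,3R)-7-(benzyloxy)-1-[3,4-bis(benzyloxy)-5-methoxyphenyl]-2,3-dihydroxy-3-(hydroxymethyl)-6-methoxy-1,2,3,4-tetrahydronaphthalene-2-carboxylic acid (single enantiomer of 24) | COc1cc2c(cc1OCc1ccccc1)[C@H](c1cc(OCc3ccccc3)c(OCc3ccccc3)c(OC)c1)[C@@](O)(C(=O)O)[C@](O)(CO)C2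
A1 | alternative 1 | C1–C2 epoxy alcohol with C2 hydroxymethyl group and C3/C9 acetonide, epoxide oxygen cis to C9 (tri-O-benzyl) | COc1cc2c(cc1OCc1ccccc1)[C@]3(c1cc(OCc5ccccc5)c(OCc5ccccc5)c(OC)c1)O[C@]3(CO)[C@](OC(C)(C)O4)(C4)C2
A2 | alternative 2 | cis-fused five-membered siloxane linking the C2 oxygen to C9 on C3, with C3 tert-butyldimethylsilyl ether and C2 methyl ester (tri-O-benzyl) | COc1cc2c(cc1OCc1ccccc1)[C@H](c1cc(OCc3ccccc3)c(OCc3ccccc3)c(OC)c1)[C@@](O[Si](C)(C)C4)(C(=O)OC)[C@@]4(O[Si](C)(C)C(C)(C)C)C2
A3 | alternative 3 | methyl 7-(benzyloxy)-2,3-dihydroxy-3-(hydroxymethyl)-6-methoxy-1,2,3,4-tetrahydronaphthalene-2-carboxylate (C2 and C3 as in the target, no aryl group on C1) | COc1cc2c(cc1OCc1ccccc1)C[C@@](O)(C(=O)OC)[C@](O)(CO)C2
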